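**Retrosynthetic overview**

1. Locants: ring A is the ten-membered carbocycle C1–C10 (C1 free carbinol, C3 acetate carbon, Z olefins C4=C5 and C9=C10, C6 lactone carbinol carbon, C7 ring-fusion CH, C8 tiglate carbon, C14 = CH3 on C10, C15 = CH2OH on C4); ring B is the γ-lactone O–C6–C7–C11(=C13H2)–C12(=O). Enabling feature: C6 is an allylic carbinol carbon bonded to vinyl C5 of the Z C4=C5 olefin, its oxygen lies 1,4 to carboxyl carbon C12, and the two Z olefins stand 1,6 in ring A (a strain-poor Z,Z-cyclodeca-1,6-diene).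
2. Last disconnection, both rings in one operation: the C5–C6 bond is made by intramolecular nickel/chromium-mediated addition of the C5 vinyl iodide to the C6 aldehyde of open-chain ester 27 (closes ring A); the C6 alkoxide then lactonises onto the C12 methyl ester (closes ring B).
3. Chain 27: C2–C3 by an Ipc2B-mediated aldol of methyl ketone 14 with iodoenal 20; an Evans–Tishchenko reduction then sets C1 and places the acetate on O3.
4. Ketone 14: C7–C8 by catalytic asymmetric Nozaki–Hiyama allylation of (Z)-3-iodobut-2-enal with a Morita–Baylis–Hillman-derived 2-(methoxycarbonyl)allyl bromide (sets C7 and C8, brings C11–C13); C1–C2 by Stille acetylation.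
5. Iodoenal 20: β-iodo Morita–Baylis–Hillman reaction of methyl propiolate with formaldehyde (fixes the C4=C5 geometry and C15).

Key step: step 16

Remark: the side-chain ester is the (E)-2-methylbut-2-enoate (tiglate) as drawn; CIP letters of intermediates change with substituent priorities although no centre is inverted after it is set.

**Route**

Step 1
Reactants: 1 but-2-yn-1-ol
Product: 3 (2Z)-3-iodobut-2-en-1-ol, via cyclic alkenylalanate 2 (not isolated)
Conditions: NaAlH2(OCH2CH2OMe)2, THF, 0 °C to rt; then I2, THF, −78 °C to 0 °C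
Reagents that add atoms: iodine, II
Why: Hydroxyl-directed trans-hydroalumination of a propargylic alcohol puts aluminium on the future C10 in a five-membered alanate cis to the CH2O group, and iodinolysis with retention gives the Z vinyl iodide.

Step 2
Reactants: 3 (2Z)-3-iodobut-2-en-1-ol
Product: 4 (2Z)-3-iodobut-2-enal
Conditions: MnO2, CH2Cl2, rt
Reagents that add atoms: none
Why: Allylic oxidation with MnO2 is neutral and leaves the vinyl iodide and its Z geometry untouched.

Step 3
Reactants: 5 methyl acrylate; 6 [(4-methoxybenzyl)oxy]acetaldehyde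
Product: 7 racemic Morita–Baylis–Hillman alcohol
Conditions: DABCO (0.5 equiv), 1,4-dioxane/H2O, rt
Reagents that add atoms: none
Why: Morita–Baylis–Hillman reaction of an acrylate with an activated α-alkoxy aldehyde; the racemic carbinol centre disappears in step 4.

Step 4
Reactants: 7 racemic Morita–Baylis–Hillman alcohol
Product: 8 methyl (2Z)-2-(bromomethyl)-4-[(4-methoxybenzyl)oxy]but-2-enoate
Conditions: NBS, Me2S, CH2Cl2, 0 °C to rt
Reagents that add atoms: N-bromosuccinimide, O=C1CCC(=O)N1Br
Why: Corey–Kim-type activation of the alcohol and SN2′ delivery of bromide should give the rearranged primary allylic bromide as the thermodynamically preferred Z isomer (ester trans to the alkoxymethyl group).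

Step 5
Reactants: 4 (2Z)-3-iodobut-2-enal; 8 allylic bromide
Product: 10 (7S,8S)-syn hydroxy ester, via trimethylsilyl ether 9 (not isolated)
Conditions: CrCl2 (10 mol%), chiral 1,8-bis(4-isopropyl-4,5-dihydrooxazol-2-yl)carbazole ligand (antipode for Si-face attack, 12 mol%), Mn powder, Me3SiCl, iPr2NEt (cat.), THF, rt; then aqueous citric acid, THF, 0 °C
Reagents that add atoms: none
Why: Catalytic asymmetric Nozaki–Hiyama allylation with a 2-(alkoxycarbonyl)allyl bromide: the allylchromium keeps C6 cis to the CH2–Cr carbon, so a chair transition state should give the syn C7/C8 adduct, the ligand antipode is chosen to direct attack to the Si face of enal 4, and the vinyl iodide is inert in the absence of nickel.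

Step 6
Reactants: 10 (7S,8S)-syn hydroxy ester
Product: 11 C8 tiglate
Conditions: tigloyl chloride, pyridine, DMAP (cat.), CH2Cl2, 0 °C to rt
Reagents that add atoms: (2E)-2-methylbut-2-enoyl chloride, C/C=C(\C)C(Cl)=O
Why: DMAP-catalysed acylation through the acylpyridinium ion esterifies the C8 allylic alcohol before it can lactonise onto C12 and keeps the E geometry of the tiglate.

Step 7
Reactants: 11 C8 tiglate; 12 tributyl(1-ethoxyethenyl)stannane
Product: 14 Z-enone methyl ketone, via 2-ethoxydiene 13 (not isolated)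
Conditions: Pd(PPh3)4 (5 mol%), CuI (10 mol%), DMF, rt; then 1 M HCl, THF, 0 °C
Reagents that add atoms: water, O
Why: Stille coupling of the vinyl iodide with retention of the Z geometry followed by mild enol-ether hydrolysis delivers the C1 methyl ketone (acetyl anion equivalent) without touching the esters or the PMB ether.

Step 8
Reactants: 15 methyl prop-2-ynoate; 16 formaldehyde (monomer from paraformaldehyde, THF solution)
Product: 17 methyl (2Z)-2-(hydroxymethyl)-3-iodoprop-2-enoate
Conditions: MgI2, CH2Cl2, 0 °C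
Reagents that add atoms: magnesium diiodide, [Mg+2].[I-].[I-]
Why: β-Iodo Morita–Baylis–Hillman reaction: iodide adds to the propiolate and the magnesium β-iodoallenolate is trapped by formaldehyde, which should give kinetically the Z acrylate with iodine cis to the ester.

Step 9
Reactants: 17 methyl (2Z)-2-(hydroxymethyl)-3-iodoprop-2-enoate
Product: 18 O15 silyl ether
Conditions: TBSCl, imidazole, DMF, 0 °C to rt
Reagents that add atoms: tert-butyl(chloro)dimethylsilane, CC(C)(C)[Si](C)(C)Cl
Why: Standard silylation of the primary allylic alcohol protects O15.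

Step 10
Reactants: 18 O15 silyl ether
Product: 19 (2E)-allylic alcohol
Conditions: iBu2AlH (2.2 equiv), CH2Cl2, −78 °C; aqueous potassium sodium tartrate
Reagents that add atoms: none
Why: 1,2-Reduction of the enoate with iBu2AlH at low temperature gives the allylic alcohol without touching the vinyl iodide or the silyl ether.

Step 11
Reactants: 19 (2E)-allylic alcohol
Product: 20 (2Z)-2-({[tert-butyl(dimethyl)silyl]oxy}methyl)-3-iodoprop-2-enal
Conditions: MnO2, CH2Cl2, rt
Reagents that add atoms: none
Why: Allylic oxidation with MnO2 gives the enal with iodine held cis to the formyl carbon (the future C3).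

Step 12
Reactants: 14 Z-enone methyl ketone; 20 iodoenal
Product: 23 (3S)-β-hydroxy ketone, via enol borinate 21 (not isolated), via boron aldolate 22 (not isolated)
Conditions: (+)-Ipc2BCl (from (−)-α-pinene), Et3N, Et2O, −78 to 0 °C; then 20, −78 to −20 °C; then H2O2, MeOH, pH 7 buffer, 0 °C
Reagents that add atoms: none
Why: Ipc2B-mediated boron aldol reaction of a methyl ketone: only the C2 methyl group is enolised, and the isopinocampheyl ligands of the (+)-reagent should direct the enolate to the Si face of enal 20 to set C3 as S under reagent control, the minor C3 epimer being removed by chromatography.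

Step 13
Reactants: 23 (3S)-β-hydroxy ketone
Product: 24 (1S,3S)-anti-diol 3-acetate
Conditions: SmI2 (0.3 equiv), MeCHO (8 equiv), THF, −10 °C
Reagents that add atoms: acetaldehyde, CC=O
Why: Evans–Tishchenko reduction: the trivalent-samarium-bound hemiacetal of O3 with acetaldehyde delivers hydride intramolecularly to the C1 ketone through a chair-like bicyclic transition state, which should set C1 as S (1,3-anti) and leaves the acetate on O3 and the C1 hydroxyl free.

Step 14
Reactants: 24 (1S,3S)-anti-diol 3-acetate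
Product: 25 O1,O15-bis-silyl ether
Conditions: TBSOTf, 2,6-lutidine, CH2Cl2, −78 °C
Reagents that add atoms: tert-butyldimethylsilyl trifluoromethanesulfonate, CC(C)(C)[Si](C)(C)OS(=O)(=O)C(F)(F)F
Why: Silylation with the silyl triflate at low temperature caps the C1 hydroxyl before the acetate can migrate from O3.

Step 15
Reactants: 25 O1,O15-bis-silyl ether
Product: 27 open-chain C6 aldehyde, via primary alcohol 26 (not isolated)
Conditions: DDQ, CH2Cl2/pH 7 buffer, 0 °C; phase separation and drying; then Dess–Martin periodinane, NaHCO3, CH2Cl2, 0 °C; crude 27 used at once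
Reagents that add atoms: none
Why: Oxidative PMB cleavage with DDQ and immediate Dess–Martin oxidation give the C6 aldehyde without a basic or acidic stage, so the labile C7 centre (α to the aldehyde, allylic, β to the tiglate) should neither epimerise nor eliminate and the γ-hydroxy ester 26 has no time to lactonise.

Step 16
Reactants: 27 open-chain C6 aldehyde
Product: 29 O1,O15-bis(tert-butyldimethylsilyl) derivative of the target, via hydroxy ester 28 (not isolated)
Conditions: CrCl2 (15 equiv), NiCl2 (0.15 equiv), degassed DMSO/THF, rt, slow addition of 27 to a final 2 mM; aqueous sodium serinate work-up; then PPTS (cat.), benzene, 40 °C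
Reagents that add atoms: none
Why: Zerovalent nickel (formed from NiCl2 by CrCl2) inserts into the C5–I bond with retention of the Z geometry, transmetalation gives a vinyl species of trivalent chromium that adds to the C6 aldehyde, and the γ-hydroxy acrylate 28 so formed loses methanol under mild acid to close the lactone. The closest known reaction types are the Nozaki–Hiyama–Kishi closure of medium rings from ω-iodoalkenyl aldehydes and the lactonisation of γ-hydroxy α-methylene esters. Ring A closes in a 10-exo-trig mode (C5 onto the C6 carbonyl) and is a Z,Z-cyclodeca-1,6-diene, the least strained ten-membered diene, so the two Z olefins made in steps 1 and 8 pre-organise the chain, and ring B closes in a 5-exo-trig mode (O6 onto C12). The new stereocentre C6 is controlled by C7: in the Felkin–Anh arrangement the C7–C8 bond stands anti to the incoming C5 and the carbonyl oxygen lies on the side of C11, which should give 6R (O6 syn to C11 and 1,3-anti to the C8 acyloxy group, whose dipole favours the same sense). The step needs chemoselectivity for the aldehyde over three esters and an acrylate, which the low basicity and carbonyl selectivity of organochromium reagents secure, and it needs ring closure to outrun dimerisation, which high dilution and the two Z olefins secure. The 6R alcohol gives the trans-fused lactone 29, whereas any 6S epimer would give a cis-fused isomer that is removed by chromatography.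

Step 17
Reactants: 29 O1,O15-bis(tert-butyldimethylsilyl) derivative of the target
Product: 30 target
Conditions: HF·pyridine, pyridine, THF, 0 °C to rt
Reagents that add atoms: none
Why: Desilylation with buffered HF·pyridine removes both silyl ethers under mildly acidic conditions that should spare the acetate, the tiglate and the α-methylene lactone.

**Compound list**

1 | but-2-yn-1-ol | CC#CCO | starting material
2 | cyclic sodium alkenylalanate of 1 (five-membered C–Al–O ring, two 2-methoxyethoxy groups on Al) | CC1=CCO[Al-]1(OCCOC)OCCOC.[Na+] | intermediate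
3 | (2Z)-3-iodobut-2-en-1-ol | OC/C=C(/C)I | intermediate
4 | (2Z)-3-iodobut-2-enal | O=C/C=C(/C)I | intermediate
5 | methyl acrylate | C=CC(=O)OC | starting material
6 | [(4-methoxybenzyl)oxy]acetaldehyde | O=CCOCc1ccc(OC)cc1 | starting material
7 | methyl 3-hydroxy-4-[(4-methoxybenzyl)oxy]-2-methylidenebutanoate (racemic) | C=C(C(=O)OC)C(O)COCc1ccc(OC)cc1 | intermediate
8 | methyl (2Z)-2-(bromomethyl)-4-[(4-methoxybenzyl)oxy]but-2-enoate | COC(=O)/C(CBr)=C/COCc1ccc(OC)cc1 | intermediate
9 | methyl (3S,4S,5Z)-6-iodo-3-{[(4-methoxybenzyl)oxy]methyl}-2-methylidene-4-[(trimethylsilyl)oxy]hept-5-enoate | C=C(C(=O)OC)[C@@H](COCc1ccc(OC)cc1)[C@H](O[Si](C)(C)C)/C=C(/C)I | intermediate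
10 | methyl (3S,4S,5Z)-4-hydroxy-6-iodo-3-{[(4-methoxybenzyl)oxy]methyl}-2-methylidenehept-5-enoate (7S,8S in ring locants) | C=C(C(=O)OC)[C@@H](COCc1ccc(OC)cc1)[C@H](O)/C=C(/C)I | intermediate
11 | methyl (3S,4S,5Z)-6-iodo-3-{[(4-methoxybenzyl)oxy]methyl}-2-methylidene-4-{[(2E)-2-methylbut-2-enoyl]oxy}hept-5-enoate | C=C(C(=O)OC)[C@@H](COCc1ccc(OC)cc1)[C@H](OC(=O)/C(C)=C/C)/C=C(/C)I | intermediate
12 | tributyl(1-ethoxyethenyl)stannane | C=C(OCC)[Sn](CCCC)(CCCC)CCCC | starting material
13 | methyl (3S,4R,5Z)-7-ethoxy-3-{[(4-methoxybenzyl)oxy]methyl}-6-methyl-2-methylidene-4-{[(2E)-2-methylbut-2-enoyl]oxy}octa-5,7-dienoate | C=C(C(=O)OC)[C@@H](COCc1ccc(OC)cc1)[C@H](OC(=O)/C(C)=C/C)/C=C(/C)C(=C)OCC | intermediate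
14 | methyl (3S,4R,5Z)-3-{[(4-methoxybenzyl)oxy]methyl}-6-methyl-2-methylidene-4-{[(2E)-2-methylbut-2-enoyl]oxy}-7-oxooct-5-enoate (7S,8R in ring locants) | C=C(C(=O)OC)[C@@H](COCc1ccc(OC)cc1)[C@H](OC(=O)/C(C)=C/C)/C=C(/C)C(C)=O | intermediate
15 | methyl prop-2-ynoate | C#CC(=O)OC | starting material
16 | formaldehyde (from paraformaldehyde) | C=O | starting material
17 | methyl (2Z)-2-(hydroxymethyl)-3-iodoprop-2-enoate | COC(=O)/C(CO)=C\I | intermediate
18 | methyl (2Z)-2-({[tert-butyl(dimethyl)silyl]oxy}methyl)-3-iodoprop-2-enoate | COC(=O)/C(CO[Si](C)(C)C(C)(C)C)=C\I | intermediate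
19 | (2E)-2-({[tert-butyl(dimethyl)silyl]oxy}methyl)-3-iodoprop-2-en-1-ol | OC/C(CO[Si](C)(C)C(C)(C)C)=C\I | intermediate
20 | (2Z)-2-({[tert-butyl(dimethyl)silyl]oxy}methyl)-3-iodoprop-2-enal | O=C/C(CO[Si](C)(C)C(C)(C)C)=C\I | intermediate
21 | enol diisopinocampheylborinate of 14 (B–O on C1, C2 = CH2; 7S,8R) | C=C(C(=O)OC)[C@@H](COCc1ccc(OC)cc1)[C@H](OC(=O)/C(C)=C/C)/C=C(/C)C(=C)OB([C@H]1C[C@H]2C[C@@H]([C@@H]1C)C2(C)C)[C@H]1C[C@H]2C[C@@H]([C@@H]1C)C2(C)C | intermediate
22 | diisopinocampheylboron aldolate of 23 (B–O on C3; 3S,7S,8R) | C=C(C(=O)OC)[C@@H](COCc1ccc(OC)cc1)[C@H](OC(=O)/C(C)=C/C)/C=C(/C)C(=O)C[C@H](OB([C@H]1C[C@H]2C[C@@H]([C@@H]1C)C2(C)C)[C@H]1C[C@H]2C[C@@H]([C@@H]1C)C2(C)C)/C(CO[Si](C)(C)C(C)(C)C)=C\I | intermediate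
23 | methyl (3S,4R,5Z,9S,10Z)-10-({[tert-butyl(dimethyl)silyl]oxy}methyl)-9-hydroxy-11-iodo-3-{[(4-methoxybenzyl)oxy]methyl}-6-methyl-2-methylidene-4-{[(2E)-2-methylbut-2-enoyl]oxy}-7-oxoundeca-5,10-dienoate (3S,7S,8R in ring locants) | C=C(C(=O)OC)[C@@H](COCc1ccc(OC)cc1)[C@H](OC(=O)/C(C)=C/C)/C=C(/C)C(=O)C[C@H](O)/C(CO[Si](C)(C)C(C)(C)C)=C\I | intermediate
24 | methyl (3S,4R,5Z,7S,9S,10Z)-9-(acetyloxy)-10-({[tert-butyl(dimethyl)silyl]oxy}methyl)-7-hydroxy-11-iodo-3-{[(4-methoxybenzyl)oxy]methyl}-6-methyl-2-methylidene-4-{[(2E)-2-methylbut-2-enoyl]oxy}undeca-5,10-dienoate (1S,3S,7S,8R in ring locants) | C=C(C(=O)OC)[C@@H](COCc1ccc(OC)cc1)[C@H](OC(=O)/C(C)=C/C)/C=C(/C)[C@@H](O)C[C@H](OC(C)=O)/C(CO[Si](C)(C)C(C)(C)C)=C\I | intermediate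
25 | methyl (3S,4R,5Z,7S,9S,10Z)-9-(acetyloxy)-7-{[tert-butyl(dimethyl)silyl]oxy}-10-({[tert-butyl(dimethyl)silyl]oxy}methyl)-11-iodo-3-{[(4-methoxybenzyl)oxy]methyl}-6-methyl-2-methylidene-4-{[(2E)-2-methylbut-2-enoyl]oxy}undeca-5,10-dienoate | C=C(C(=O)OC)[C@@H](COCc1ccc(OC)cc1)[C@H](OC(=O)/C(C)=C/C)/C=C(/C)[C@@H](O[Si](C)(C)C(C)(C)C)C[C@H](OC(C)=O)/C(CO[Si](C)(C)C(C)(C)C)=C\I | intermediate
26 | methyl (3S,4R,5Z,7S,9S,10Z)-9-(acetyloxy)-7-{[tert-butyl(dimethyl)silyl]oxy}-10-({[tert-butyl(dimethyl)silyl]oxy}methyl)-3-(hydroxymethyl)-11-iodo-6-methyl-2-methylidene-4-{[(2E)-2-methylbut-2-enoyl]oxy}undeca-5,10-dienoate | C=C(C(=O)OC)[C@@H](CO)[C@H](OC(=O)/C(C)=C/C)/C=C(/C)[C@@H](O[Si](C)(C)C(C)(C)C)C[C@H](OC(C)=O)/C(CO[Si](C)(C)C(C)(C)C)=C\I | intermediate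
27 | methyl (3R,4R,5Z,7S,9S,10Z)-9-(acetyloxy)-7-{[tert-butyl(dimethyl)silyl]oxy}-10-({[tert-butyl(dimethyl)silyl]oxy}methyl)-3-formyl-11-iodo-6-methyl-2-methylidene-4-{[(2E)-2-methylbut-2-enoyl]oxy}undeca-5,10-dienoate (1S,3S,7R,8R in ring locants) | C=C(C(=O)OC)[C@@H](C=O)[C@H](OC(=O)/C(C)=C/C)/C=C(/C)[C@@H](O[Si](C)(C)C(C)(C)C)C[C@H](OC(C)=O)/C(CO[Si](C)(C)C(C)(C)C)=C\I | intermediate
28 | methyl 2-[(1S,2R,3Z,5S,7S,8Z,10R)-7-(acetyloxy)-5-{[tert-butyl(dimethyl)silyl]oxy}-8-({[tert-butyl(dimethyl)silyl]oxy}methyl)-10-hydroxy-4-methyl-2-{[(2E)-2-methylbut-2-enoyl]oxy}cyclodeca-3,8-dien-1-yl]prop-2-enoate (1S,3S,6R,7S,8R in ring locants) | C=C(C(=O)OC)[C@@H]1[C@H](OC(=O)/C(C)=C/C)/C=C(/C)[C@@H](O[Si](C)(C)C(C)(C)C)C[C@H](OC(C)=O)/C(CO[Si](C)(C)C(C)(C)C)=C\[C@H]1O | intermediate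
29 | O1,O15-bis(tert-butyldimethylsilyl) derivative of the target (1S,3S,6R,7R,8R; 4Z,9Z) | C=C1C(=O)O[C@@H]2/C=C(/CO[Si](C)(C)C(C)(C)C)[C@@H](OC(C)=O)C[C@H](O[Si](C)(C)C(C)(C)C)/C(C)=C\[C@@H](OC(=O)/C(C)=C/C)[C@@H]12 | intermediate
30 | target (1S,3S,6R,7R,8R; 4Z,9Z) | C=C1C(=O)O[C@@H]2/C=C(/CO)[C@@H](OC(C)=O)C[C@H](O)/C(C)=C\[C@@H](OC(=O)/C(C)=C/C)[C@@H]12 | target

**Step count and risks**

Total: 17 steps. Longest linear sequence: 11 steps (steps 1, 2, 5, 6, 7, 12, 13, 14, 15, 16, 17 from but-2-yn-1-ol).

The three steps most likely to fail: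

Step 16. The ring closure may attack the wrong face of C6, be outrun by oligomerisation, or be preceded by loss of the C7 configuration or β-elimination of the tiglate in aldehyde 27. The fallback sets the C6 centre by reagent-controlled reduction instead of in the ring closure. It sets out from 28 taken as a C6-epimeric mixture (acid stage left out) and comes back to the route at 28. Dess–Martin periodinane with NaHCO3 in CH2Cl2 at 0 °C should give the ring A C6 ketone F1. Reduction with catecholborane and the 2-methyl-CBS-oxazaborolidine antipode that delivers hydride to the Si face of C6 (CBS reduction of a conjugated enone) should return 28 as the 6R epimer. This is lactonised with PPTS as in step 16 to give 29.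

Step 5. The allylchromium may lose the PMB-oxy group by β-elimination when the metal migrates to C7, and the syn preference or the facial selectivity may be poor. The fallback replaces chromium by boron and sets out from bromide 8, coming back at 10. B2pin2 with Pd2(dba)3 (cat.) in DMSO at rt should give allylboronate F2, which is configurationally stable and cannot place a metal on C7. Its addition to enal 4 through a closed chair transition state under chiral phosphoric acid catalysis (TRIP antipode chosen for Si-face attack, toluene, −30 °C) should give the syn alcohol 10 after hydrolytic work-up.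

Step 12. Reagent control by the boron ligands on a methyl-ketone enolate may give insufficient facial selectivity at C3, so that a C3 epimer mixture has to be separated. The fallback sets out from ketone 14 and comes back at 23. Me3SiOTf and Et3N in CH2Cl2 at 0 °C should give silyl enol ether F3. A Lewis-base-catalysed Mukaiyama aldol reaction with enal 20 (SiCl4, chiral binaphthyl-derived bisphosphoramide antipode chosen for the Si face, iPr2NEt, CH2Cl2, −78 °C) should give 23 after aqueous KF/NaHCO3 work-up.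

**Further compounds**

F1 | step 16 | methyl 2-[(1R,2R,3Z,5S,7S,8Z)-7-(acetyloxy)-5-{[tert-butyl(dimethyl)silyl]oxy}-8-({[tert-butyl(dimethyl)silyl]oxy}methyl)-4-methyl-2-{[(2E)-2-methylbut-2-enoyl]oxy}-10-oxocyclodeca-3,8-dien-1-yl]prop-2-enoate | C=C(C(=O)OC)[C@@H]1[C@H](OC(=O)/C(C)=C/C)/C=C(/C)[C@@H](O[Si](C)(C)C(C)(C)C)C[C@H](OC(C)=O)/C(CO[Si](C)(C)C(C)(C)C)=C\C1=O
F2 | step 5 | methyl (2E)-4-[(4-methoxybenzyl)oxy]-2-[(4,4,5,5-tetramethyl-1,3,2-dioxaborolan-2-yl)methyl]but-2-enoate | COC(=O)/C(CB1OC(C)(C)C(C)(C)O1)=C/COCc1ccc(OC)cc1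
F3 | step 12 | methyl (3S,4R,5Z)-3-{[(4-methoxybenzyl)oxy]methyl}-6-methyl-2-methylidene-4-{[(2E)-2-methylbut-2-enoyl]oxy}-7-[(trimethylsilyl)oxy]octa-5,7-dienoate | C=C(C(=O)OC)[C@@H](COCc1ccc(OC)cc1)[C@H](OC(=O)/C(C)=C/C)/C=C(/C)C(=C)O[Si](C)(C)C
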